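**Retrosynthetic overview**
1. Isochandalone 11 comes from its 7-O-MOM ether 10 by acetal cleavage.
2. The C6 prenyl group of 10 comes from aryl 1,1-dimethylallyl ether 9 by aromatic Claisen rearrangement. The key bond is the O5–C(Me)2 bond, made by Pd-catalysed allylic etherification of the chelated 5-OH of 5 (new on this substrate class).
3. The pyran on ring B of 5 comes from the 4'-O-(1,1-dimethylpropargyl) ether 4 (O-alkylation, then Claisen / 1,5-H shift / oxa-6π closure).
4. Ether 4 comes from 7-O-MOM genistein 2 and genistein 1; the three hydroxyls are told apart by acidity (O7 first, O4' second, chelated O5 last).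
5. Ring order: rings A and C are bought with genistein; the only ring built is the chromene pyran on ring B (step 2); the prenyl group goes on last.

Assumption: the target has no stereocentre and no stereogenic double bond, so it is achiral and no stereocontrol is needed.

**Route**

Step 1
Reactants: 1 genistein
Product: 2 5-hydroxy-3-(4-hydroxyphenyl)-7-(methoxymethoxy)-4H-chromen-4-one (7-O-MOM genistein)
Conditions: MOMCl (1.05 equiv), K2CO3 (1.1 equiv), acetone, 0 °C to rt
Reagents that add atoms: chloromethyl methyl ether, COCCl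
Why: The 7-OH (a vinylogous carboxylic acid, pKa about 7) is the only hydroxyl ionised by one equivalent of K2CO3, the 4'-OH being clearly less acidic and the 5-OH locked in a hydrogen bond to the C4 carbonyl, so this Williamson-type O-alkylation goes to O7.

Step 2
Reactants: 2 7-O-MOM genistein; 3 3-chloro-3-methylbut-1-yne
Product: 5 3-(2,2-dimethyl-2H-chromen-6-yl)-5-hydroxy-7-(methoxymethoxy)-4H-chromen-4-one (7-O-MOM isoderrone), via aryl 1,1-dimethylpropargyl ether 4 (not isolated)
Conditions: K2CO3 (2 equiv), KI (10 mol %), CuI (2 mol %), acetone, 56 °C; then filter, o-xylene, 140 °C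
Reagents that add atoms: none
Why: With O7 masked and O5 chelated only the 4'-phenoxide is alkylated (copper-assisted Williamson etherification with a tertiary propargylic chloride), and on heating ether 4 undergoes aromatic propargyl Claisen rearrangement, 1,5-hydrogen shift and oxa-6π electrocyclisation to close the 2,2-dimethylpyran; the two ortho positions of ring B are equivalent, so one chromene results.

Step 3
Reactants: 6 2-methylbut-3-en-2-ol
Product: 8 tert-butyl 2-methylbut-3-en-2-yl carbonate, via lithium 2-methylbut-3-en-2-olate 7 (not isolated)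
Conditions: n-BuLi (1.0 equiv), THF, 0 °C; then Boc2O, 0 °C to rt; H2O work-up
Reagents that add atoms: di-tert-butyl dicarbonate, CC(C)(C)OC(=O)OC(=O)OC(C)(C)C
Why: Acylation of the lithium alkoxide of a tertiary allylic alcohol by Boc2O (mixed carbonate formation) is the standard way to an ionisable tert-prenyl donor for Tsuji–Trost chemistry.

Step 4
Reactants: 5 7-O-MOM isoderrone; 8 tert-butyl 2-methylbut-3-en-2-yl carbonate
Product: 10 3-(2,2-dimethyl-2H-chromen-6-yl)-5-hydroxy-7-(methoxymethoxy)-6-(3-methylbut-2-en-1-yl)-4H-chromen-4-one (7-O-MOM isochandalone), via aryl 1,1-dimethylallyl ether 9 (not isolated)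
Conditions: 8 (3 equiv), Pd(PPh3)4 (5 mol %), THF, 0 °C to rt; then short silica plug, PhMe, 110 °C
Reagents that add atoms: none
Why: Proposed new method: zerovalent palladium ionises carbonate 8 to a cationic 1,1-dimethylallyl-palladium complex whose counter-ion loses CO2 to give tert-butoxide, a base strong enough to break the O5–H···O4 chelate inside the ion pair, so the only free hydroxyl of 5 is delivered as a phenoxide to the more substituted allyl terminus (kinetic, branched C–O bond formation) to give ether 9; after removal of palladium, heating triggers an aromatic Claisen rearrangement whose only open ortho position is C6 and which transposes the allyl unit into the normal prenyl group; the closest known reaction type is the palladium-catalysed Tsuji–Trost reverse prenylation of ordinary phenols followed by Claisen rearrangement, which has not been shown for an intramolecularly hydrogen-bonded peri-hydroxy ketone such as a 5-hydroxyisoflavone.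

Step 5
Reactants: 10 7-O-MOM isochandalone
Product: 11 isochandalone
Conditions: 3 M aq. HCl, MeOH, 50 °C
Reagents that add atoms: none
Why: Acid-catalysed methanolysis of the MOM acetal (standard MOM ether cleavage) is fast in dilute HCl at moderate temperature, conditions under which prenyl and 2,2-dimethylchromene groups on related isoflavones generally survive.

**Compound list**
1 | genistein, 5,7-dihydroxy-3-(4-hydroxyphenyl)-4H-chromen-4-one | O=c1c(-c2ccc(O)cc2)coc2cc(O)cc(O)c12 | starting material
2 | 5-hydroxy-3-(4-hydroxyphenyl)-7-(methoxymethoxy)-4H-chromen-4-one (7-O-MOM genistein) | COCOc1cc(O)c2c(=O)c(-c3ccc(O)cc3)coc2c1 | intermediate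
3 | 3-chloro-3-methylbut-1-yne | C#CC(C)(C)Cl | starting material
4 | 5-hydroxy-7-(methoxymethoxy)-3-[4-(2-methylbut-3-yn-2-yloxy)phenyl]-4H-chromen-4-one (aryl 1,1-dimethylpropargyl ether) | COCOc1cc(O)c2c(=O)c(-c3ccc(OC(C)(C)C#C)cc3)coc2c1 | intermediate
5 | 3-(2,2-dimethyl-2H-chromen-6-yl)-5-hydroxy-7-(methoxymethoxy)-4H-chromen-4-one (7-O-MOM isoderrone) | COCOc1cc(O)c2c(=O)c(-c3ccc4c(c3)C=CC(C)(C)O4)coc2c1 | intermediate
6 | 2-methylbut-3-en-2-ol | C=CC(C)(C)O | starting material
7 | lithium 2-methylbut-3-en-2-olate | [Li+].[O-]C(C)(C)C=C | intermediate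
8 | tert-butyl 2-methylbut-3-en-2-yl carbonate | C=CC(C)(C)OC(=O)OC(C)(C)C | intermediate
9 | 3-(2,2-dimethyl-2H-chromen-6-yl)-7-(methoxymethoxy)-5-(2-methylbut-3-en-2-yloxy)-4H-chromen-4-one (aryl 1,1-dimethylallyl ether) | COCOc1cc(OC(C)(C)C=C)c2c(=O)c(-c3ccc4c(c3)C=CC(C)(C)O4)coc2c1 | intermediate
10 | 3-(2,2-dimethyl-2H-chromen-6-yl)-5-hydroxy-7-(methoxymethoxy)-6-(3-methylbut-2-en-1-yl)-4H-chromen-4-one (7-O-MOM isochandalone) | COCOc1cc2occ(-c3ccc4c(c3)C=CC(C)(C)O4)c(=O)c2c(O)c1CC=C(C)C | intermediate
11 | isochandalone, 3-(2,2-dimethyl-2H-chromen-6-yl)-5,7-dihydroxy-6-(3-methylbut-2-en-1-yl)-4H-chromen-4-one | CC(C)=CCc1c(O)cc2occ(-c3ccc4c(c3)C=CC(C)(C)O4)c(=O)c2c1O | target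

**Step count and risks**
Total steps: 5. Longest linear sequence: 4 steps (1 → 2 → 5 → 10 → 11); step 3 is a one-step side branch for the reagent.

The three steps most likely to fail:

Step 4 (the proposed new step). The chelated 5-hydroxyl may be too poor a nucleophile, or the linear O-prenyl ether or C-allylation may win. The fallback uses known chemistry, sets out from compound 5 and comes back to the route at compound 9. Compound 5 is O-alkylated with 3-chloro-3-methylbut-1-yne 3 under forcing copper-assisted Williamson conditions (Cs2CO3, KI, CuI cat., DMF, 70 °C; hydrogen-bonded ortho-hydroxy aryl ketones are known to react this way). This gives 3-(2,2-dimethyl-2H-chromen-6-yl)-7-(methoxymethoxy)-5-(2-methylbut-3-yn-2-yloxy)-4H-chromen-4-one F1. Its terminal alkyne is semi-hydrogenated (H2, Pd/CaCO3 poisoned with Pb(OAc)2, quinoline, EtOAc, rt) to ether 9, which is heated in PhMe as in step 4 to give 10.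

Step 2. The etherification with the tertiary propargylic chloride may be sluggish, or the thermal stage may decompose material. The fallback sets out from compound 2 and comes back at compound 5. The non-chelated 4'-OH is reverse-prenylated with carbonate 8 (1.2 equiv, Pd(PPh3)4, THF, 0 °C; established for ordinary phenols) to give 5-hydroxy-7-(methoxymethoxy)-3-[4-(2-methylbut-3-en-2-yloxy)phenyl]-4H-chromen-4-one F2. Aromatic Claisen rearrangement (PhMe, 110 °C) gives 5-hydroxy-3-[4-hydroxy-3-(3-methylbut-2-en-1-yl)phenyl]-7-(methoxymethoxy)-4H-chromen-4-one F3. Dehydrogenative cyclisation with DDQ (1.1 equiv, benzene, 80 °C; hydride abstraction to an ortho-quinone methide, then oxa-6π closure) forms the chromene ring of 5.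

Step 5. Acid may cyclise the 6-prenyl group onto O5 or O7. The fallback sets out from compound 5 and comes back at compound 11; it moves the acid step to a stage without a prenyl group and ends with fluoride. The MOM ether of 5 is cleaved (3 M aq. HCl, MeOH, 50 °C) to 3-(2,2-dimethyl-2H-chromen-6-yl)-5,7-dihydroxy-4H-chromen-4-one (isoderrone) F4. Its only non-chelated hydroxyl is silylated (TIPSCl, imidazole, DMF, rt) to 3-(2,2-dimethyl-2H-chromen-6-yl)-5-hydroxy-7-[tri(propan-2-yl)silyloxy]-4H-chromen-4-one F5. This is taken through the step 4 sequence with carbonate 8, via 3-(2,2-dimethyl-2H-chromen-6-yl)-5-(2-methylbut-3-en-2-yloxy)-7-[tri(propan-2-yl)silyloxy]-4H-chromen-4-one F6 (not isolated), to 3-(2,2-dimethyl-2H-chromen-6-yl)-5-hydroxy-6-(3-methylbut-2-en-1-yl)-7-[tri(propan-2-yl)silyloxy]-4H-chromen-4-one F7. Desilylation (Bu4NF, AcOH, THF, 0 °C) gives 11. If step 4 itself fails on F5, the propargylation and semi-hydrogenation described for step 4 are used instead.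

**Further compounds**
F1 | step 4 | 3-(2,2-dimethyl-2H-chromen-6-yl)-7-(methoxymethoxy)-5-(2-methylbut-3-yn-2-yloxy)-4H-chromen-4-one | COCOc1cc(OC(C)(C)C#C)c2c(=O)c(-c3ccc4c(c3)C=CC(C)(C)O4)coc2c1
F2 | step 2 | 5-hydroxy-7-(methoxymethoxy)-3-[4-(2-methylbut-3-en-2-yloxy)phenyl]-4H-chromen-4-one | COCOc1cc(O)c2c(=O)c(-c3ccc(OC(C)(C)C=C)cc3)coc2c1
F3 | step 2 | 5-hydroxy-3-[4-hydroxy-3-(3-methylbut-2-en-1-yl)phenyl]-7-(methoxymethoxy)-4H-chromen-4-one | COCOc1cc(O)c2c(=O)c(-c3ccc(O)c(CC=C(C)C)c3)coc2c1
F4 | step 5 | 3-(2,2-dimethyl-2H-chromen-6-yl)-5,7-dihydroxy-4H-chromen-4-one (isoderrone) | Oc1cc(O)c2c(=O)c(-c3ccc4c(c3)C=CC(C)(C)O4)coc2c1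
F5 | step 5 | 3-(2,2-dimethyl-2H-chromen-6-yl)-5-hydroxy-7-[tri(propan-2-yl)silyloxy]-4H-chromen-4-one | CC(C)[Si](Oc1cc(O)c2c(=O)c(-c3ccc4c(c3)C=CC(C)(C)O4)coc2c1)(C(C)C)C(C)C
F6 | step 5 | 3-(2,2-dimethyl-2H-chromen-6-yl)-5-(2-methylbut-3-en-2-yloxy)-7-[tri(propan-2-yl)silyloxy]-4H-chromen-4-one | CC(C)[Si](Oc1cc(OC(C)(C)C=C)c2c(=O)c(-c3ccc4c(c3)C=CC(C)(C)O4)coc2c1)(C(C)C)C(C)C
F7 | step 5 | 3-(2,2-dimethyl-2H-chromen-6-yl)-5-hydroxy-6-(3-methylbut-2-en-1-yl)-7-[tri(propan-2-yl)silyloxy]-4H-chromen-4-one | CC(C)[Si](Oc1cc2occ(-c3ccc4c(c3)C=CC(C)(C)O4)c(=O)c2c(O)c1CC=C(C)C)(C(C)C)C(C)C
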